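**Retrosynthetic overview**

1. The target is reached from methyl 2α-silyloxy-8-oxo-17-norlabd-13(Z)-en-15-oate by C8 methylenation, inversion of C2 (oxidation, α-face hydride), ester hydrolysis and acetylation.
2. The side chain is cut at C12–C13: B-alkyl Suzuki coupling of a C11=C12 vinyl group (from the C11 ester) with methyl (Z)-3-iodobut-2-enoate, which carries the 13Z geometry.
3. The strategy rests on C9, which lies between C8 (the future methylene-bearing carbon) and C11. C9 is therefore the α-carbon of a C8-keto C11-ester, and the C9–C10 bond of ring B is cut to give a keto ester tethered through C6–C7 to the C5=C10 alkene of ring A.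
4. Ring A is bought as (4R,6R)-actinol. Its carbinol carbon becomes C2 and relays chirality to C5, C9 and C10. The tether is built by enol triflate formation, Heck coupling with butenone, conjugate reduction and carboxylation.
5. Ring order: ring A from actinol, ring B by acid-promoted cation–olefin closure (step 6).

Key step: step 6

Remarks on the chemistry:
- Labdane numbering is used throughout (ring A C1–C5/C10, ring B C5–C10, chain C11–C16, C17 on C8, C18/C19 on C4, C20 on C10). α is the face opposite the C10 methyl.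
- The target is (2R,5S,9S,10S): 2β-OAc (axial), 5α-H, 9α-H, 10β-CH3, 13Z.
- A tert-butyldiphenylsilyl ether is used at C2 because it must survive SnCl4/HCl, TsOH and aqueous HCl.
- Methyl (Z)-3-iodobut-2-enoate is made in one step (step 11) rather than assumed to be purchasable.

**Route**

Step 1
Reactants: 1 (4R,6R)-actinol
Product: 2 (4R,6R)-4-(tert-butyldiphenylsilyloxy)-2,2,6-trimethylcyclohexanone
Conditions: TBDPSCl, imidazole, DMF, rt
Reagents that add atoms: tert-butyl(chloro)diphenylsilane, CC(C)(C)[Si](Cl)(c1ccccc1)c1ccccc1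
Why: Standard silylation of an unhindered secondary alcohol; no stereocentre is touched.

Step 2
Reactants: 2 (4R,6R)-4-(tert-butyldiphenylsilyloxy)-2,2,6-trimethylcyclohexanone
Product: 4 (R)-4-(tert-butyldiphenylsilyloxy)-2,6,6-trimethylcyclohex-1-en-1-yl trifluoromethanesulfonate, via lithium enolate 3 (not isolated)
Conditions: LDA, THF, −78 → 0 °C; PhNTf2, 0 °C → rt
Reagents that add atoms: N-phenylbis(trifluoromethanesulfonimide), O=S(=O)(N(c1ccccc1)S(=O)(=O)C(F)(F)F)C(F)(F)F
Why: The ketone has a single α-hydrogen, so enolate O-triflation can give only the tetrasubstituted enol triflate; the C6 stereocentre is deliberately erased and the carbinol centre is untouched.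

Step 3
Reactants: 4 enol triflate; 5 but-3-en-2-one
Product: 6 (E)-4-[(R)-4-(tert-butyldiphenylsilyloxy)-2,6,6-trimethylcyclohex-1-en-1-yl]but-3-en-2-one
Conditions: Pd(OAc)2 (5 mol %), PPh3, Et3N, DMF, 70 °C
Reagents that add atoms: none
Why: Heck reaction of an alkenyl triflate with an enone; syn insertion and syn β-hydride elimination should give the E-dienone.

Step 4
Reactants: 6 (E)-dienone
Product: 8 4-[(R)-4-(tert-butyldiphenylsilyloxy)-2,6,6-trimethylcyclohex-1-en-1-yl]butan-2-one, via triethylsilyl enol ether 7 (not isolated)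
Conditions: Et3SiH, RhCl(PPh3)3 (1 mol %), toluene, 50 °C; then 1 M HCl, THF, 0 °C, brief
Reagents that add atoms: none
Why: Rhodium-catalysed 1,4-hydrosilylation of the enone (the method known for β-ionone) should reduce only the disubstituted C=C, and the twisted tetrasubstituted ring alkene is left alone; mild hydrolysis of the silyl enol ether frees the ketone.

Step 5
Reactants: 8 methyl ketone; 9 dimethyl carbonate
Product: 10 methyl 5-[(R)-4-(tert-butyldiphenylsilyloxy)-2,6,6-trimethylcyclohex-1-en-1-yl]-3-oxopentanoate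
Conditions: NaH, (MeO)2CO, THF, reflux; AcOH quench at 0 °C
Reagents that add atoms: none
Why: Claisen-type carboxylation of a methyl ketone; the reaction is reversible and drains to the enolate of the less substituted β-keto ester, so acylation should occur at the methyl group.

Step 6
Reactants: 10 β-keto ester
Product: 11 methyl 2α-(tert-butyldiphenylsilyloxy)-8-oxo-12,13,14,15,16,17-hexanorlabdan-11-oate
Conditions: SnCl4 (2 equiv), CH2Cl2, −20 °C → rt
Reagents that add atoms: none
Why: SnCl4 binds the β-keto ester as a chelated tin enolate, and the HCl thus released reversibly protonates C5 of the tetrasubstituted C5=C10 alkene; the tertiary C10 cation is captured by the enol carbon C9, which is the known acid-promoted cation–olefin cyclisation of dihydro-β-ionone-derived β-keto esters. Ring B closes 6-endo with respect to the C5=C10 alkene (enol-endo with respect to C8=C9) through a chair in which the C6 tether is equatorial on ring A and the new C10–C9 bond develops equatorially, so H-5 and CH3-20 become trans-diaxial (trans-decalin). H-5 and C9 therefore sit on the same α face of ring A, so the ring fusion comes from a stepwise, net cis addition through the cation and not from a concerted antiperiplanar addition. The absolute sense is relayed from C2: reversible protonation makes both C5-epimeric cations available, and closure should run through the chair with the C2 silyloxy group equatorial (2α, 10β-CH3), because the other chair places it syn-diaxial to the axial C4 methyl and the developing C10 methyl. C9 is expected as the equatorial 9β-ester, the thermodynamic epimer of an enolisable β-keto ester. The step needs C- over O-capture of the cation, which the tin chelate favours, and survival of the C2 ether, for which the acid-stable TBDPS group was chosen.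

Step 7
Reactants: 11 bicyclic keto ester
Product: 12 methyl 2α-(tert-butyldiphenylsilyloxy)-8,8-(ethylenedioxy)-12,13,14,15,16,17-hexanorlabdan-11-oate
Conditions: ethylene glycol, TsOH (cat.), benzene, reflux, Dean–Stark
Reagents that add atoms: ethylene glycol, OCCO
Why: Acid-catalysed ketalisation with water removal masks the C8 ketone; the TBDPS ether tolerates these conditions and C9 stays in its equatorial, thermodynamic configuration.

Step 8
Reactants: 12 ketal ester
Product: 13 2α-(tert-butyldiphenylsilyloxy)-8,8-(ethylenedioxy)-12,13,14,15,16,17-hexanorlabdan-11-ol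
Conditions: LiAlH4, THF, 0 °C → rt
Reagents that add atoms: none
Why: Hydride reduction of the ester to the primary C11 alcohol; ketal and silyl ether are inert and C9 is no longer enolisable.

Step 9
Reactants: 13 C11 alcohol
Product: 14 2α-(tert-butyldiphenylsilyloxy)-8,8-(ethylenedioxy)-12,13,14,15,16,17-hexanorlabdan-11-al
Conditions: Dess–Martin periodinane, pyridine, CH2Cl2, rt
Reagents that add atoms: none
Why: Buffered Dess–Martin oxidation gives the aldehyde without acid that could open the β-ketal; the aldehyde is equatorial at C9, so epimerisation is not a concern.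

Step 10
Reactants: 14 C11 aldehyde
Product: 15 2α-(tert-butyldiphenylsilyloxy)-8,8-(ethylenedioxy)-13,14,15,16,17-pentanorlabd-11-ene
Conditions: Ph3PCH3Br, KOtBu (slightly less than 1 equiv per phosphonium), THF, 0 °C; then 14, −78 → 0 °C
Reagents that add atoms: methyltriphenylphosphonium bromide, C[P+](c1ccccc1)(c1ccccc1)c1ccccc1.[Br-]
Why: Wittig methylenation installs C12; addition of the unhindered ylide to the aldehyde at low temperature should outrun C9 deprotonation and β-elimination of the ketal oxygen.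

Step 11
Reactants: 16 methyl but-2-ynoate
Product: 17 methyl (Z)-3-iodobut-2-enoate
Conditions: NaI, AcOH, 110 °C
Reagents that add atoms: sodium iodide, [Na+].[I-]
Why: Conjugate hydroiodination of an ynoate proceeds by anti addition of H and I, which places iodine cis to the ester (Z).

Step 12
Reactants: 15 vinyl ketal; 17 methyl (Z)-3-iodobut-2-enoate
Product: 19 methyl 2α-(tert-butyldiphenylsilyloxy)-8,8-(ethylenedioxy)-17-norlabd-13(Z)-en-15-oate, via B-alkyl-9-BBN 18 (not isolated)
Conditions: 9-BBN, THF, 0 → 50 °C; then 17, Pd(dppf)Cl2 (5 mol %), AsPh3, aq. Cs2CO3, DMF, rt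
Reagents that add atoms: none
Why: Anti-Markovnikov hydroboration puts boron on C12, and the B-alkyl Suzuki–Miyaura coupling forms C12–C13 with retention of the iodoalkene geometry, so C12 ends up cis to the ester (13Z).

Step 13
Reactants: 19 ketal enoate
Product: 20 methyl 2α-(tert-butyldiphenylsilyloxy)-8-oxo-17-norlabd-13(Z)-en-15-oate
Conditions: 2 M HCl, THF, rt
Reagents that add atoms: water, O
Why: Aqueous acid hydrolysis of the dioxolane; the TBDPS ether and the Z-enoate are stable to dilute acid, and C9 keeps its equatorial side chain.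

Step 14
Reactants: 20 C8 ketone
Product: 21 methyl 2α-(tert-butyldiphenylsilyloxy)labda-8(17),13(Z)-dien-15-oate
Conditions: Zn, CH2Br2, TiCl4 (Takai–Lombardo reagent), THF/CH2Cl2, 0 °C → rt
Reagents that add atoms: dibromomethane, BrCBr
Why: Takai–Lombardo methylenation is non-basic and selective for ketones over esters, so neither C9 nor the Z-enoate should be disturbed while C17 is installed.

Step 15
Reactants: 21 silyl ether
Product: 22 methyl 2α-hydroxylabda-8(17),13(Z)-dien-15-oate
Conditions: TBAF, AcOH, THF, rt → 45 °C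
Reagents that add atoms: none
Why: Fluoride cleavage of the silyl ether, buffered with acetic acid so that the methyl enoate is neither hydrolysed nor isomerised.

Step 16
Reactants: 22 2α-alcohol
Product: 23 methyl 2-oxolabda-8(17),13(Z)-dien-15-oate
Conditions: Dess–Martin periodinane, pyridine, CH2Cl2, rt
Reagents that add atoms: none
Why: Mild oxidation of the secondary alcohol to the C2 ketone; both alkenes are inert and no enolisable stereocentre is adjacent.

Step 17
Reactants: 23 C2 ketone
Product: 24 methyl 2β-hydroxylabda-8(17),13(Z)-dien-15-oate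
Conditions: L-Selectride, THF, −78 °C; H2O quench
Reagents that add atoms: none
Why: The β face of C2 is screened by the two syn-axial methyls (C10-CH3 and 4β-CH3), so the bulky hydride should add from the α face to give the axial 2β-alcohol; the β,β-disubstituted enoate is not reduced at −78 °C.

Step 18
Reactants: 24 2β-hydroxy ester
Product: 25 2β-hydroxylabda-8(17),13(Z)-dien-15-oic acid
Conditions: LiOH, THF/MeOH/H2O, 40 °C; then 1 M HCl to pH 4 at 0 °C
Reagents that add atoms: lithium hydroxide, [Li+].[OH-]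
Why: Saponification of the methyl ester by acyl substitution leaves the trisubstituted Z-alkene in place; hydrolysis precedes acetylation because the acetate would not survive it.

Step 19
Reactants: 25 hydroxy acid
Product: 27 2β-acetoxylabda-8(17),13(Z)-dien-15-oic acid (target), via mixed acetic anhydride 26 (not isolated)
Conditions: Ac2O, DMAP, pyridine, rt → 40 °C; then H2O/THF, rt; NaH2PO4 to pH 4
Reagents that add atoms: acetic anhydride, CC(=O)OC(C)=O
Why: DMAP-catalysed acylation esterifies the hindered axial 2β-hydroxyl with retention; the carboxyl group is carried as its mixed anhydride, which water cleaves at the more electrophilic acetyl carbonyl to return the free acid.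

**Compound list**

1 | (4R,6R)-4-hydroxy-2,2,6-trimethylcyclohexanone (actinol) | C[C@@H]1C[C@@H](O)CC(C)(C)C1=O | starting material
2 | (4R,6R)-4-(tert-butyldiphenylsilyloxy)-2,2,6-trimethylcyclohexanone | C[C@@H]1C[C@@H](O[Si](c2ccccc2)(c2ccccc2)C(C)(C)C)CC(C)(C)C1=O | intermediate
3 | lithium (R)-4-(tert-butyldiphenylsilyloxy)-2,6,6-trimethylcyclohex-1-en-1-olate (not isolated) | [Li]OC1=C(C)C[C@@H](O[Si](c2ccccc2)(c2ccccc2)C(C)(C)C)CC1(C)C | intermediate
4 | (R)-4-(tert-butyldiphenylsilyloxy)-2,6,6-trimethylcyclohex-1-en-1-yl trifluoromethanesulfonate | O=S(=O)(OC1=C(C)C[C@@H](O[Si](c2ccccc2)(c2ccccc2)C(C)(C)C)CC1(C)C)C(F)(F)F | intermediate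
5 | but-3-en-2-one | C=CC(C)=O | starting material
6 | (E)-4-[(R)-4-(tert-butyldiphenylsilyloxy)-2,6,6-trimethylcyclohex-1-en-1-yl]but-3-en-2-one | CC(=O)/C=C/C1=C(C)C[C@@H](O[Si](c2ccccc2)(c2ccccc2)C(C)(C)C)CC1(C)C | intermediate
7 | triethylsilyl enol ether of 8, (Z)-2-(triethylsilyloxy)but-2-ene form; geometry immaterial (not isolated) | CC[Si](CC)(CC)O/C(C)=C\CC1=C(C)C[C@@H](O[Si](c2ccccc2)(c2ccccc2)C(C)(C)C)CC1(C)C | intermediate
8 | 4-[(R)-4-(tert-butyldiphenylsilyloxy)-2,6,6-trimethylcyclohex-1-en-1-yl]butan-2-one | CC(=O)CCC1=C(C)C[C@@H](O[Si](c2ccccc2)(c2ccccc2)C(C)(C)C)CC1(C)C | intermediate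
9 | dimethyl carbonate | COC(=O)OC | starting material
10 | methyl 5-[(R)-4-(tert-butyldiphenylsilyloxy)-2,6,6-trimethylcyclohex-1-en-1-yl]-3-oxopentanoate | COC(=O)CC(=O)CCC1=C(C)C[C@@H](O[Si](c2ccccc2)(c2ccccc2)C(C)(C)C)CC1(C)C | intermediate
11 | methyl 2α-(tert-butyldiphenylsilyloxy)-8-oxo-12,13,14,15,16,17-hexanorlabdan-11-oate (trans-decalin; 5α-H, 9α-H, 10β-CH3) | COC(=O)[C@H]1C(=O)CC[C@H]2C(C)(C)C[C@H](O[Si](c3ccccc3)(c3ccccc3)C(C)(C)C)C[C@]12C | intermediate
12 | methyl 2α-(tert-butyldiphenylsilyloxy)-8,8-(ethylenedioxy)-12,13,14,15,16,17-hexanorlabdan-11-oate | COC(=O)[C@H]1C2(OCCO2)CC[C@H]3C(C)(C)C[C@H](O[Si](c4ccccc4)(c4ccccc4)C(C)(C)C)C[C@]13C | intermediate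
13 | 2α-(tert-butyldiphenylsilyloxy)-8,8-(ethylenedioxy)-12,13,14,15,16,17-hexanorlabdan-11-ol | OC[C@H]1C2(OCCO2)CC[C@H]3C(C)(C)C[C@H](O[Si](c4ccccc4)(c4ccccc4)C(C)(C)C)C[C@]13C | intermediate
14 | 2α-(tert-butyldiphenylsilyloxy)-8,8-(ethylenedioxy)-12,13,14,15,16,17-hexanorlabdan-11-al | O=C[C@H]1C2(OCCO2)CC[C@H]3C(C)(C)C[C@H](O[Si](c4ccccc4)(c4ccccc4)C(C)(C)C)C[C@]13C | intermediate
15 | 2α-(tert-butyldiphenylsilyloxy)-8,8-(ethylenedioxy)-13,14,15,16,17-pentanorlabd-11-ene (9β-vinyl) | C=C[C@H]1C2(OCCO2)CC[C@H]3C(C)(C)C[C@H](O[Si](c4ccccc4)(c4ccccc4)C(C)(C)C)C[C@]13C | intermediate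
16 | methyl but-2-ynoate | CC#CC(=O)OC | starting material
17 | methyl (Z)-3-iodobut-2-enoate | C/C(I)=C/C(=O)OC | intermediate
18 | 12-(9-borabicyclo[3.3.1]nonan-9-yl)-2α-(tert-butyldiphenylsilyloxy)-8,8-(ethylenedioxy)-13,14,15,16,17-pentanorlabdane (not isolated) | B1(C2CCCC1CCC2)CC[C@H]3C4(OCCO4)CC[C@H]5C(C)(C)C[C@H](O[Si](c6ccccc6)(c6ccccc6)C(C)(C)C)C[C@]35C | intermediate
19 | methyl 2α-(tert-butyldiphenylsilyloxy)-8,8-(ethylenedioxy)-17-norlabd-13(Z)-en-15-oate | COC(=O)/C=C(/C)CC[C@H]1C2(OCCO2)CC[C@H]3C(C)(C)C[C@H](O[Si](c4ccccc4)(c4ccccc4)C(C)(C)C)C[C@]13C | intermediate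
20 | methyl 2α-(tert-butyldiphenylsilyloxy)-8-oxo-17-norlabd-13(Z)-en-15-oate | COC(=O)/C=C(/C)CC[C@H]1C(=O)CC[C@H]2C(C)(C)C[C@H](O[Si](c3ccccc3)(c3ccccc3)C(C)(C)C)C[C@]12C | intermediate
21 | methyl 2α-(tert-butyldiphenylsilyloxy)labda-8(17),13(Z)-dien-15-oate | COC(=O)/C=C(/C)CC[C@H]1C(=C)CC[C@H]2C(C)(C)C[C@H](O[Si](c3ccccc3)(c3ccccc3)C(C)(C)C)C[C@]12C | intermediate
22 | methyl 2α-hydroxylabda-8(17),13(Z)-dien-15-oate | COC(=O)/C=C(/C)CC[C@H]1C(=C)CC[C@H]2C(C)(C)C[C@H](O)C[C@]12C | intermediate
23 | methyl 2-oxolabda-8(17),13(Z)-dien-15-oate | COC(=O)/C=C(/C)CC[C@H]1C(=C)CC[C@H]2C(C)(C)CC(=O)C[C@]12C | intermediate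
24 | methyl 2β-hydroxylabda-8(17),13(Z)-dien-15-oate | COC(=O)/C=C(/C)CC[C@H]1C(=C)CC[C@H]2C(C)(C)C[C@@H](O)C[C@]12C | intermediate
25 | 2β-hydroxylabda-8(17),13(Z)-dien-15-oic acid | OC(=O)/C=C(/C)CC[C@H]1C(=C)CC[C@H]2C(C)(C)C[C@@H](O)C[C@]12C | intermediate
26 | acetic 2β-acetoxylabda-8(17),13(Z)-dien-15-oic anhydride (not isolated) | CC(=O)OC(=O)/C=C(/C)CC[C@H]1C(=C)CC[C@H]2C(C)(C)C[C@@H](OC(C)=O)C[C@]12C | intermediate
27 | (2R,5S,9S,10S)-2-acetoxylabda-8(17),13(Z)-dien-15-oic acid (CNP0255148.1) | C=C1CC[C@H]2C(C)(C)C[C@@H](OC(C)=O)C[C@]2(C)[C@H]1CC/C(C)=C\C(=O)O | target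

**Step count**

Total: 19 steps. Longest linear sequence: 18 steps (steps 1–10 and 12–19 from actinol); step 11 is a one-step side branch.

**Steps most likely to fail**

Step 6 (key cyclisation). The C10 cation may be captured by the enol oxygen instead of C9, or may lose a proton to ring-alkene isomers that cyclise slowly. Long exposure to SnCl4/HCl may also erode the silyl ether, and incomplete equatorial preference of the C2 group would lower the facial selectivity. The fallback sets out from 10 and returns at 11, and replaces the enol by a carbon-only π-nucleophile. Compound 10 is converted with NaH and diethyl chlorophosphate (Et2O, 0 °C) into the (Z)-enol diethyl phosphate F1. Nickel-catalysed coupling of F1 with Me3SiCH2MgCl (Ni(acac)2, THF) should give the (Z)-3-(trimethylsilylmethyl)pent-2-enoate allylsilane F2, whose γ-carbon is C9. Acid-promoted allylsilane-terminated cyclisation of F2 (SnCl4, CH2Cl2, −78 → 0 °C) should close the same C9–C10 bond with loss of silicon and give the 8(17)-methylene ester F3. Ozonolysis of F3 (O3, CH2Cl2/MeOH, −78 °C; Me2S) returns keto ester 11.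

Step 3 (Heck coupling). Migratory insertion of butenone at the alkenylpalladium centre, flanked by the C2' methyl and the gem-dimethyl carbon, may be slow, so that triflate reduction and catalyst decomposition take over. The fallback sets out from 4 and returns at 8, and forms the same C–C bond by transmetalation instead of insertion. 2-Methyl-2-vinyl-1,3-dioxolane is hydroborated with 9-BBN (THF) to the alkylborane F4. B-alkyl Suzuki coupling of F4 with 4 (Pd(dppf)Cl2, AsPh3, aq. Cs2CO3, DMF) should give the saturated ketal F5. Hydrolysis of F5 (PPTS, acetone/H2O) gives ketone 8 directly, which also removes the need for step 4.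

Step 14 (C8 methylenation). Methylene transfer to the hindered C8 carbonyl may be slow, and forcing it with Lewis acid or with a basic ylide risks isomerising the Z-enoate or epimerising C9. The fallback sets out from 15 and returns at 21, and places C17 before the enoate exists. Hydroboration–oxidation of 15 (9-BBN; NaOH, H2O2) gives the C12 alcohol F6. Ketal hydrolysis (2 M HCl, THF) gives the keto alcohol F7. Wittig methylenation with excess Ph3P=CH2 (no base-sensitive group is present) gives the 8(17)-ene alcohol F8. Appel-type iodination (I2, PPh3, imidazole) gives the C12 iodide F9. Zinc insertion (Zn, LiCl, THF) gives the alkylzinc iodide F10, and Negishi coupling of F10 with 17 (Pd(PPh3)4, THF) should give 21 with retention of the Z geometry.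

**Further compounds**

F1 | step 6 | methyl (Z)-3-(diethoxyphosphoryloxy)-5-[(R)-4-(tert-butyldiphenylsilyloxy)-2,6,6-trimethylcyclohex-1-en-1-yl]pent-2-enoate | COC(=O)/C=C(\OP(=O)(OCC)OCC)CCC1=C(C)C[C@@H](O[Si](c2ccccc2)(c2ccccc2)C(C)(C)C)CC1(C)C
F2 | step 6 | methyl (Z)-3-(trimethylsilylmethyl)-5-[(R)-4-(tert-butyldiphenylsilyloxy)-2,6,6-trimethylcyclohex-1-en-1-yl]pent-2-enoate | COC(=O)/C=C(\C[Si](C)(C)C)CCC1=C(C)C[C@@H](O[Si](c2ccccc2)(c2ccccc2)C(C)(C)C)CC1(C)C
F3 | step 6 | methyl 2α-(tert-butyldiphenylsilyloxy)-12,13,14,15,16-pentanorlabd-8(17)-en-11-oate | COC(=O)[C@H]1C(=C)CC[C@H]2C(C)(C)C[C@H](O[Si](c3ccccc3)(c3ccccc3)C(C)(C)C)C[C@]12C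
F4 | step 3 | 9-[2-(2-methyl-1,3-dioxolan-2-yl)ethyl]-9-borabicyclo[3.3.1]nonane | CC1(CCB2C3CCCC2CCC3)OCCO1
F5 | step 3 | 2-{2-[(R)-4-(tert-butyldiphenylsilyloxy)-2,6,6-trimethylcyclohex-1-en-1-yl]ethyl}-2-methyl-1,3-dioxolane | CC1(CCC2=C(C)C[C@@H](O[Si](c3ccccc3)(c3ccccc3)C(C)(C)C)CC2(C)C)OCCO1
F6 | step 14 | 2α-(tert-butyldiphenylsilyloxy)-8,8-(ethylenedioxy)-13,14,15,16,17-pentanorlabdan-12-ol | OCC[C@H]1C2(OCCO2)CC[C@H]3C(C)(C)C[C@H](O[Si](c4ccccc4)(c4ccccc4)C(C)(C)C)C[C@]13C
F7 | step 14 | 2α-(tert-butyldiphenylsilyloxy)-12-hydroxy-13,14,15,16,17-pentanorlabdan-8-one | OCC[C@H]1C(=O)CC[C@H]2C(C)(C)C[C@H](O[Si](c3ccccc3)(c3ccccc3)C(C)(C)C)C[C@]12C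
F8 | step 14 | 2α-(tert-butyldiphenylsilyloxy)-13,14,15,16-tetranorlabd-8(17)-en-12-ol | OCC[C@H]1C(=C)CC[C@H]2C(C)(C)C[C@H](O[Si](c3ccccc3)(c3ccccc3)C(C)(C)C)C[C@]12C
F9 | step 14 | 2α-(tert-butyldiphenylsilyloxy)-12-iodo-13,14,15,16-tetranorlabd-8(17)-ene | ICC[C@H]1C(=C)CC[C@H]2C(C)(C)C[C@H](O[Si](c3ccccc3)(c3ccccc3)C(C)(C)C)C[C@]12C
F10 | step 14 | [2α-(tert-butyldiphenylsilyloxy)-13,14,15,16-tetranorlabd-8(17)-en-12-yl]zinc iodide | I[Zn]CC[C@H]1C(=C)CC[C@H]2C(C)(C)C[C@H](O[Si](c3ccccc3)(c3ccccc3)C(C)(C)C)C[C@]12C
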